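**Retrosynthetic overview**
- The target is reached from a ten-membered carbocycle by the two lactonizations (C15→O6 butenolide, then C12→O8 methylene lactone) and desilylation, all after the carbocycle exists.
- The ten-membered ring is closed at C6–C7, the bond that germacrene A synthase makes (farnesyl C1–C10), by an intramolecular aqueous indium Barbier allylation of a 2-(bromomethyl)enoate onto a γ-hydroxybutenolide acting as its open (Z)-4-oxo-2-enoic acid; C6 and C7 are set here from C8.
- The acyclic C15 precursor comes from singlet-oxygen unmasking of a 2-silylfuran (C15 acid and C6 aldehyde) and Appel bromination at C13.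
- That precursor comes from a B-alkyl Suzuki coupling (C1–C10) of an (S)-furyl allyl isobutyrate (C3 by asymmetric vinylzinc addition) with a (Z)-vinyl iodide (C8 by Zn-ProPhenol alkynylation, C13 by hydroalumination and formaldehyde).
- Ring order: carbocycle, then 15,6-butenolide, then 12,8-α-methylene lactone.

Assumption: mikanolide-type germacrane numbering is used (C12→O8 and C15→O6 lactones, 3-O-isobutyryl, 14-OH); on it the target is (3S,6R,7S,8R) and the cyclase-made bond is C6–C7.

**Route**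

Step 1
Reactants: 1 furan-3-carbaldehyde
Product: 5 2-(trimethylsilyl)furan-3-carbaldehyde, via lithium amino alkoxide 2 (not isolated), via C2-lithiated amino alkoxide 3 (not isolated), via C2-silylated amino alkoxide 4 (not isolated)
Conditions: LiN(Me)CH2CH2NMe2 (from the amine and n-BuLi), THF, −78 °C; n-BuLi, −20 °C; TMSCl, −78 °C to rt; H2O
Reagents that add atoms: trimethylsilyl chloride C[Si](C)(C)Cl
Why: Comins in-situ protection of the aldehyde as an α-amino alkoxide followed by chelation-directed ortho-lithiation puts lithium at C2 (between the ring oxygen and the masked formyl group), and silylation there later fixes the regiochemistry of furan oxidation; no stereocenter is formed.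

Step 2
Reactants: 5 2-(trimethylsilyl)furan-3-carbaldehyde
Product: 7 (1S)-1-[2-(trimethylsilyl)furan-3-yl]prop-2-en-1-yl 2-methylpropanoate, via vinylzinc alkoxide 6 (not isolated)
Conditions: Zn(CH=CH2)2 (1.5 equiv), (2S)-(−)-3-exo-morpholinoisoborneol (5 mol %), toluene, 0 °C; then (iPrCO)2O, DMAP (cat.), 0 °C to rt
Reagents that add atoms: divinylzinc C=C[Zn]C=C; isobutyric anhydride CC(C)C(=O)OC(=O)C(C)C
Why: Amino-alcohol-catalysed enantioselective alkenylzinc addition (Oppolzer/Noyori type) delivers the vinyl group to the Si face of the aldehyde to set C3 as S, and the zinc alkoxide is acylated in the same pot so the isobutyrate is in place from the start.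

Step 3
Reactants: 8 tert-butyldimethyl(prop-2-yn-1-yloxy)silane
Product: 11 4-[(tert-butyldimethylsilyl)oxy]but-2-ynal, via lithium acetylide 9 (not isolated), via hemiaminal alkoxide 10 (not isolated)
Conditions: n-BuLi, THF, −78 °C; DMF, −78 to 0 °C; inverse quench into aq. KH2PO4
Reagents that add atoms: N,N-dimethylformamide CN(C)C=O
Why: Formylation of a lithium acetylide with DMF (Bouveault-type); the buffered inverse quench stops dimethylamine adding back to the ynal.

Step 4
Reactants: 11 4-[(tert-butyldimethylsilyl)oxy]but-2-ynal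
Product: 12 (2Z)-4-[(tert-butyldimethylsilyl)oxy]-3-iodobut-2-enal
Conditions: NaI (1.5 equiv), AcOH, rt, dark
Reagents that add atoms: sodium iodide [Na+].[I-]
Why: Conjugate anti-hydroiodination of the ynal gives the kinetic Z β-iodo enal, which fixes the future C9=C10 geometry (CHO trans to CH2OTBS, iodine in the place later taken by C1).

Step 5
Reactants: 12 (2Z)-4-[(tert-butyldimethylsilyl)oxy]-3-iodobut-2-enal, 13 methyl prop-2-ynoate
Product: 15 methyl (4R,5Z)-7-[(tert-butyldimethylsilyl)oxy]-4-hydroxy-6-iodohept-5-en-2-ynoate, via methylzinc alkynylide 14 (not isolated)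
Conditions: Me2Zn (3 equiv), (S,S)-ProPhenol (20 mol %), Ph3PO (40 mol %), toluene, 4 °C
Reagents that add atoms: none
Why: Trost Zn-ProPhenol alkynylation of an enal, in which the dinuclear zinc catalyst delivers the alkynyl group to one aldehyde face to set C8 as the 4R carbinol; the sense of induction of (S,S)-ProPhenol is not certain for this β-iodo enal, so the ligand antipode is used if it proves opposite.

Step 6
Reactants: 15 methyl (4R,5Z)-7-[(tert-butyldimethylsilyl)oxy]-4-hydroxy-6-iodohept-5-en-2-ynoate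
Product: 17 methyl (2E,4S,5Z)-7-[(tert-butyldimethylsilyl)oxy]-4-hydroxy-2-(hydroxymethyl)-6-iodohepta-2,5-dienoate, via cyclic vinylalanate 16 (not isolated)
Conditions: NaAlH2(OCH2CH2OMe)2 (Red-Al, 1.6 equiv), THF, −72 °C; then CH2O (gas, from paraformaldehyde), −72 to −20 °C
Reagents that add atoms: formaldehyde C=O
Why: Proposed new method: the C8 alkoxy-aluminate delivers hydride to C7 and leaves aluminium on C11 in a five-membered chelate (trans-hydroalumination), and this α-aluminio enoate then adds to formaldehyde with retention so that C13 ends cis to C8 and the ester trans (no lactonization); the closest known reactions are the Red-Al trans-reduction of γ-hydroxy ynoates with proton or iodine quench and the vinylalumination of aldehydes, and C8 is untouched (the descriptor changes to S only because the iodine now decides CIP priority).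

Step 7
Reactants: 7 (1S)-1-[2-(trimethylsilyl)furan-3-yl]prop-2-en-1-yl 2-methylpropanoate, 17 methyl (2E,4S,5Z)-7-[(tert-butyldimethylsilyl)oxy]-4-hydroxy-2-(hydroxymethyl)-6-iodohepta-2,5-dienoate
Product: 19 methyl (2E,4R,5E,9S)-6-{[(tert-butyldimethylsilyl)oxy]methyl}-4-hydroxy-2-(hydroxymethyl)-9-[(2-methylpropanoyl)oxy]-9-[2-(trimethylsilyl)furan-3-yl]nona-2,5-dienoate, via B-alkyl-9-BBN 18 (not isolated)
Conditions: 9-BBN (1.4 equiv), THF, 0 °C to rt; then 17, Pd(dppf)Cl2 (5 mol %), AsPh3, aq. K3PO4, DMF, rt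
Reagents that add atoms: none
Why: Anti-Markovnikov hydroboration of the terminal vinyl group and B-alkyl Suzuki–Miyaura coupling with retention at the vinyl iodide form C1–C10 with C8 cis to C1; the free hydroxyls, both esters and the silylfuran tolerate these conditions and no stereocenter is touched.

Step 8
Reactants: 19 methyl (2E,4R,5E,9S)-6-{[(tert-butyldimethylsilyl)oxy]methyl}-4-hydroxy-2-(hydroxymethyl)-9-[(2-methylpropanoyl)oxy]-9-[2-(trimethylsilyl)furan-3-yl]nona-2,5-dienoate
Product: 20 methyl (2Z,4R,5E,9S)-2-(bromomethyl)-6-{[(tert-butyldimethylsilyl)oxy]methyl}-4-hydroxy-9-[(2-methylpropanoyl)oxy]-9-[2-(trimethylsilyl)furan-3-yl]nona-2,5-dienoate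
Conditions: CBr4, PPh3 (1.1 equiv each), 2,6-lutidine, CH2Cl2, −30 to 0 °C
Reagents that add atoms: carbon tetrabromide BrC(Br)(Br)Br
Why: Appel bromination under neutral conditions takes the unhindered primary allylic alcohol in preference to the hindered secondary C8 alcohol, which stays free to direct the cyclization.

Step 9
Reactants: 20 methyl (2Z,4R,5E,9S)-2-(bromomethyl)-6-{[(tert-butyldimethylsilyl)oxy]methyl}-4-hydroxy-9-[(2-methylpropanoyl)oxy]-9-[2-(trimethylsilyl)furan-3-yl]nona-2,5-dienoate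
Product: 23 methyl (2Z,4R,5E,9S)-2-(bromomethyl)-6-{[(tert-butyldimethylsilyl)oxy]methyl}-4-hydroxy-9-(5-hydroxy-2-oxo-2,5-dihydrofuran-3-yl)-9-[(2-methylpropanoyl)oxy]nona-2,5-dienoate (both lactol epimers), via furan endoperoxide 21 (not isolated), via silyl ester aldehyde 22 (not isolated)
Conditions: O2, tetraphenylporphyrin (1 mol %), visible light, CH2Cl2, −78 °C; then wet SiO2
Reagents that add atoms: oxygen O=O
Why: Singlet-oxygen [4+2] cycloaddition to the 2-silylfuran (Katsumura oxidation) is followed by silyl migration that makes the silicon-bearing carbon the carboxyl carbon, so the α-substituted γ-hydroxybutenolide (C15 acid, C6 masked aldehyde) forms regiospecifically and much faster than any ene reaction of the trisubstituted alkenes.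

Step 10
Reactants: 23 methyl (2Z,4R,5E,9S)-2-(bromomethyl)-6-{[(tert-butyldimethylsilyl)oxy]methyl}-4-hydroxy-9-(5-hydroxy-2-oxo-2,5-dihydrofuran-3-yl)-9-[(2-methylpropanoyl)oxy]nona-2,5-dienoate
Product: 26 CNP0322767.4, via allylindium 24 (not isolated), via macrocyclic hydroxy ester 25 (not isolated)
Conditions: In powder (3 equiv), THF/sat. aq. NH4Cl (3:1), 23 added over 10 h to 2 mM, rt; then 2 M HCl to pH 1, rt
Reagents that add atoms: none
Why: Proposed new method: indium inserts into the allylic C–Br bond in water while the pseudo-acid opens to its (Z)-4-oxo-2-enoate (as mucohalic acids do in known indium and tin Barbier allylations, the closest precedent together with Barbier and Nozaki–Hiyama–Kishi macrocyclizations of 2-(bromomethyl)acrylates to germacranolides), and γ-attack of the Z-allylindium through a chair SE2' transition state with indium bound to O8 closes C6–C7 anti to C9 (7S) and syn to the aldehyde substituent (6R); the C6 hydroxy acid relactonizes at once to the butenolide so only O8 is left for C12, and HCl then closes the trans-fused methylene lactone and removes the TBS group.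

**Compound list**

1 | furan-3-carbaldehyde | O=Cc1ccoc1 | starting material
2 | lithium (furan-3-yl){[2-(dimethylamino)ethyl](methyl)amino}methanolate | [Li+].[O-]C(N(C)CCN(C)C)c1ccoc1 | intermediate
3 | lithium {[2-(dimethylamino)ethyl](methyl)amino}(2-lithiofuran-3-yl)methanolate | [Li+].[O-]C(N(C)CCN(C)C)c1ccoc1[Li] | intermediate
4 | lithium {[2-(dimethylamino)ethyl](methyl)amino}[2-(trimethylsilyl)furan-3-yl]methanolate | [Li+].[O-]C(N(C)CCN(C)C)c1ccoc1[Si](C)(C)C | intermediate
5 | 2-(trimethylsilyl)furan-3-carbaldehyde | O=Cc1ccoc1[Si](C)(C)C | intermediate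
6 | ethenylzinc (1S)-1-[2-(trimethylsilyl)furan-3-yl]prop-2-en-1-olate | C=C[C@H](O[Zn]C=C)c1ccoc1[Si](C)(C)C | intermediate
7 | (1S)-1-[2-(trimethylsilyl)furan-3-yl]prop-2-en-1-yl 2-methylpropanoate | C=C[C@H](OC(=O)C(C)C)c1ccoc1[Si](C)(C)C | intermediate
8 | tert-butyldimethyl(prop-2-yn-1-yloxy)silane | C#CCO[Si](C)(C)C(C)(C)C | starting material
9 | lithium 3-[(tert-butyldimethylsilyl)oxy]prop-1-yn-1-ide | [Li]C#CCO[Si](C)(C)C(C)(C)C | intermediate
10 | lithium 4-[(tert-butyldimethylsilyl)oxy]-1-(dimethylamino)but-2-yn-1-olate | [Li+].[O-]C(N(C)C)C#CCO[Si](C)(C)C(C)(C)C | intermediate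
11 | 4-[(tert-butyldimethylsilyl)oxy]but-2-ynal | O=CC#CCO[Si](C)(C)C(C)(C)C | intermediate
12 | (2Z)-4-[(tert-butyldimethylsilyl)oxy]-3-iodobut-2-enal | O=C/C=C(\I)CO[Si](C)(C)C(C)(C)C | intermediate
13 | methyl prop-2-ynoate (methyl propiolate) | C#CC(=O)OC | starting material
14 | methyl 3-(methylzincio)prop-2-ynoate | C[Zn]C#CC(=O)OC | intermediate
15 | methyl (4R,5Z)-7-[(tert-butyldimethylsilyl)oxy]-4-hydroxy-6-iodohept-5-en-2-ynoate | COC(=O)C#C[C@H](O)/C=C(\I)CO[Si](C)(C)C(C)(C)C | intermediate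
16 | sodium bis(2-methoxyethoxy) alanate of 15 after trans-hydroalumination (five-membered ring Al–O8–C8–C7=C11, Al on C11) | [Na+].COCCO[Al-]1(OCCOC)O[C@H](/C=C(\I)CO[Si](C)(C)C(C)(C)C)C=C1C(=O)OC | intermediate
17 | methyl (2E,4S,5Z)-7-[(tert-butyldimethylsilyl)oxy]-4-hydroxy-2-(hydroxymethyl)-6-iodohepta-2,5-dienoate | COC(=O)/C(CO)=C/[C@H](O)/C=C(\I)CO[Si](C)(C)C(C)(C)C | intermediate
18 | (1S)-3-(9-borabicyclo[3.3.1]nonan-9-yl)-1-[2-(trimethylsilyl)furan-3-yl]propyl 2-methylpropanoate | B1(CC[C@H](OC(=O)C(C)C)c2ccoc2[Si](C)(C)C)C2CCCC1CCC2 | intermediate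
19 | methyl (2E,4R,5E,9S)-6-{[(tert-butyldimethylsilyl)oxy]methyl}-4-hydroxy-2-(hydroxymethyl)-9-[(2-methylpropanoyl)oxy]-9-[2-(trimethylsilyl)furan-3-yl]nona-2,5-dienoate | COC(=O)/C(CO)=C/[C@H](O)/C=C(CO[Si](C)(C)C(C)(C)C)\CC[C@H](OC(=O)C(C)C)c1ccoc1[Si](C)(C)C | intermediate
20 | methyl (2Z,4R,5E,9S)-2-(bromomethyl)-6-{[(tert-butyldimethylsilyl)oxy]methyl}-4-hydroxy-9-[(2-methylpropanoyl)oxy]-9-[2-(trimethylsilyl)furan-3-yl]nona-2,5-dienoate | COC(=O)/C(CBr)=C/[C@H](O)/C=C(CO[Si](C)(C)C(C)(C)C)\CC[C@H](OC(=O)C(C)C)c1ccoc1[Si](C)(C)C | intermediate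
21 | 2,5-endoperoxide of the furan ring of 20 (1-trimethylsilyl-2,3,7-trioxabicyclo[2.2.1]hept-5-ene carrying the chain on C6) | COC(=O)/C(CBr)=C/[C@H](O)/C=C(CO[Si](C)(C)C(C)(C)C)\CC[C@H](OC(=O)C(C)C)C1=CC2OOC1([Si](C)(C)C)O2 | intermediate
22 | open-chain (Z)-4-oxo-2-enoic acid trimethylsilyl ester from 21 (C15 silyl ester, C6 aldehyde) | COC(=O)/C(CBr)=C/[C@H](O)/C=C(CO[Si](C)(C)C(C)(C)C)\CC[C@H](OC(=O)C(C)C)/C(C(=O)O[Si](C)(C)C)=C/C=O | intermediate
23 | methyl (2Z,4R,5E,9S)-2-(bromomethyl)-6-{[(tert-butyldimethylsilyl)oxy]methyl}-4-hydroxy-9-(5-hydroxy-2-oxo-2,5-dihydrofuran-3-yl)-9-[(2-methylpropanoyl)oxy]nona-2,5-dienoate, both lactol epimers | COC(=O)/C(CBr)=C/[C@H](O)/C=C(CO[Si](C)(C)C(C)(C)C)\CC[C@H](OC(=O)C(C)C)C1=CC(O)OC1=O | intermediate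
24 | allylindium reagent from 23 (C13–In bond in place of C13–Br) | COC(=O)/C(C[In])=C/[C@H](O)/C=C(CO[Si](C)(C)C(C)(C)C)\CC[C@H](OC(=O)C(C)C)C1=CC(O)OC1=O | intermediate
25 | methyl (3S,6R,7S,8R)-14-[(tert-butyldimethylsilyl)oxy]-8-hydroxy-3-[(2-methylpropanoyl)oxy]germacra-4,9,11(13)-trien-15,6-olid-12-oate (ten-membered ring, 15,6-butenolide closed, C12 methyl ester open) | O[C@@H]1/C=C(/CO[Si](C)(C)C(C)(C)C)CC[C@H](OC(=O)C(C)C)C2=C[C@@H](OC2=O)[C@H]1C(=C)C(=O)OC | intermediate
26 | CNP0322767.4, (3S,6R,7S,8R)-14-hydroxy-3-[(2-methylpropanoyl)oxy]germacra-4,9,11(13)-triene-12,8:15,6-diolide (C4=C5 trans and C9=C10 cis within the ten-membered ring) | C=C1C(=O)O[C@@H]2/C=C(/CO)CC[C@H](OC(=O)C(C)C)C3=C[C@@H](OC3=O)[C@@H]12 | target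

**Totals and risks**

Total step count: 10. Longest linear sequence: 8 steps (steps 3 to 10, from 8). The left branch (steps 1 and 2) joins at step 7.

The three steps most likely to fail are steps 10, 6 and 8.

Step 10 (ten-membered ring closure on a pseudo-acid in water). The fallback gives up the pseudo-acid as electrophile and sets out from 23. Methylation with TMSCHN2 (MeOH/toluene, 0 °C) traps the open form as the discrete aldehyde, methyl (2Z,4R,5E,9S,10Z)-2-(bromomethyl)-6-{[(tert-butyldimethylsilyl)oxy]methyl}-4-hydroxy-10-(methoxycarbonyl)-9-[(2-methylpropanoyl)oxy]-12-oxododeca-2,5,10-trienoate F1. An anhydrous Nozaki–Hiyama–Kishi allylation with CrCl2 (divalent chromium, 6 equiv, THF, 1 mM, rt) then closes C6–C7 on the free aldehyde, the C6 chromium alkoxide lactonizes onto the cis C15 methyl ester, and the route is rejoined at 25, which is treated with HCl as in step 10.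

Step 6 (formaldehyde trapping of the vinylalanate). The fallback brings in C13 by cross-coupling and sets out from 15. B-alkyl Suzuki coupling of 15 with borane 18 (conditions of step 7) first gives the coupled ynoate, methyl (4R,5E,9S)-6-{[(tert-butyldimethylsilyl)oxy]methyl}-4-hydroxy-9-[(2-methylpropanoyl)oxy]-9-[2-(trimethylsilyl)furan-3-yl]non-5-en-2-ynoate F2. Red-Al at −78 °C followed by I2 (the known trans-hydroalumination/iodination; the hindered isobutyrate is expected to survive at this temperature) gives the α-iodo enoate, methyl (2Z,4R,5E,9S)-6-{[(tert-butyldimethylsilyl)oxy]methyl}-4-hydroxy-2-iodo-9-[(2-methylpropanoyl)oxy]-9-[2-(trimethylsilyl)furan-3-yl]nona-2,5-dienoate F3. Stille coupling of F3 with Bu3SnCH2OH (Pd(PPh3)4, toluene, 80 °C) installs the hydroxymethyl group with retention and comes back to the route at 19.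

Step 8 (selective bromination next to a free bis-allylic alcohol). The fallback never makes the bromide and sets out from 19. Photooxygenation as in step 9 gives the diol pseudo-acid, methyl (2E,4R,5E,9S)-6-{[(tert-butyldimethylsilyl)oxy]methyl}-4-hydroxy-9-(5-hydroxy-2-oxo-2,5-dihydrofuran-3-yl)-2-(hydroxymethyl)-9-[(2-methylpropanoyl)oxy]nona-2,5-dienoate F4. The allylic alcohol itself is then turned into the nucleophile by umpolung (PdCl2(PhCN)2 cat., SnCl2, 1,3-dimethylimidazolidin-2-one/H2O, high dilution; π-allylpalladium to allyltin, Masuyama-type carbonyl allylation), which closes C6–C7 and comes back to the route at 25.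

**Further compounds**

F1 | step 10 | methyl (2Z,4R,5E,9S,10Z)-2-(bromomethyl)-6-{[(tert-butyldimethylsilyl)oxy]methyl}-4-hydroxy-10-(methoxycarbonyl)-9-[(2-methylpropanoyl)oxy]-12-oxododeca-2,5,10-trienoate | COC(=O)/C(CBr)=C/[C@H](O)/C=C(CO[Si](C)(C)C(C)(C)C)\CC[C@H](OC(=O)C(C)C)/C(C(=O)OC)=C/C=O
F2 | step 6 | methyl (4R,5E,9S)-6-{[(tert-butyldimethylsilyl)oxy]methyl}-4-hydroxy-9-[(2-methylpropanoyl)oxy]-9-[2-(trimethylsilyl)furan-3-yl]non-5-en-2-ynoate | COC(=O)C#C[C@H](O)/C=C(CO[Si](C)(C)C(C)(C)C)\CC[C@H](OC(=O)C(C)C)c1ccoc1[Si](C)(C)C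
F3 | step 6 | methyl (2Z,4R,5E,9S)-6-{[(tert-butyldimethylsilyl)oxy]methyl}-4-hydroxy-2-iodo-9-[(2-methylpropanoyl)oxy]-9-[2-(trimethylsilyl)furan-3-yl]nona-2,5-dienoate | COC(=O)/C(I)=C/[C@H](O)/C=C(CO[Si](C)(C)C(C)(C)C)\CC[C@H](OC(=O)C(C)C)c1ccoc1[Si](C)(C)C
F4 | step 8 | methyl (2E,4R,5E,9S)-6-{[(tert-butyldimethylsilyl)oxy]methyl}-4-hydroxy-9-(5-hydroxy-2-oxo-2,5-dihydrofuran-3-yl)-2-(hydroxymethyl)-9-[(2-methylpropanoyl)oxy]nona-2,5-dienoate | COC(=O)/C(CO)=C/[C@H](O)/C=C(CO[Si](C)(C)C(C)(C)C)\CC[C@H](OC(=O)C(C)C)C1=CC(O)OC1=O
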